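**Retrosynthetic overview**

1. The route rests on one feature of the target: C1 (CH–OH) and C4 (CH–naphthyl) are the two benzylic carbons of the anisole-fused ring and are cis, and the C2–C3 unit between them is a plain CH2–CH2. The saturated ring is therefore an ortho-quinodimethane (C1, C8a, C4a, C4) plus a two-carbon dienophile (C2–C3).
2. Target 16 ← silyl ether 15 ← removal of a C2 carboxyl from the all-cis photoenolisation/Diels–Alder adduct 12.
3. 12 ← [4+2] (bonds C1–C2 and C3–C4) of the hydroxy-ortho-quinodimethane generated by light from diarylmethane aldehyde 9, with methyl acrylate on a chiral titanium TADDOLate.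
4. 9 ← CH2–aryl bond by Negishi coupling of the naphthylzinc derived from 8-methoxynaphthalen-1-ol (para-bromination of the free naphthol, then silylation) with commercial methyl 2-(bromomethyl)-3-methoxybenzoate, then ester → CHO.
5. Ring order: the naphthalene and anisole rings are bought; the tetralin carbocycle is the only ring made, in step 6.

Key step: step 6

Assumption: the TADDOL enantiomer for the titanium template is chosen to deliver the (1S,4S) series; which one does so with an acrylate has to be established on the first adduct.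

**Route**

Step 1
Reactants: 1 8-methoxynaphthalen-1-ol
Product: 2 4-bromo-8-methoxynaphthalen-1-ol
Conditions: NBS (1.0 equiv), MeCN, −20 → 0 °C, dark
Reagents that add atoms: N-bromosuccinimide, O=C1CCC(=O)N1Br
Why: Electrophilic aromatic bromination should go to C4 because the free hydroxyl is the strongest donor (a silyl ether would hand control to the methoxy ring and C5), its hydrogen bond to the peri-methoxy oxygen disfavours OH-directed ortho delivery, and C4 is an unhindered α-position.

Step 2
Reactants: 2 4-bromo-8-methoxynaphthalen-1-ol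
Product: 3 (4-bromo-8-methoxynaphthalen-1-yl)oxy(tert-butyl)dimethylsilane
Conditions: TBSCl, imidazole, DMF, rt → 40 °C
Reagents that add atoms: tert-butyldimethylsilyl chloride, CC(C)(C)[Si](C)(C)Cl
Why: Standard silylation of a phenol masks the acidic OH before metalation, and the peri-methoxy group makes the resulting aryl silyl ether more hindered and so more robust.

Step 3
Reactants: 3 (4-bromo-8-methoxynaphthalen-1-yl)oxy(tert-butyl)dimethylsilane, 4 methyl 2-(bromomethyl)-3-methoxybenzoate
Product: 7 methyl 3-methoxy-2-{[4-(tert-butyldimethylsilyloxy)-5-methoxynaphthalen-1-yl]methyl}benzoate, via aryllithium 5 (not isolated), via arylzinc chloride 6 (not isolated)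
Conditions: n-BuLi, THF, −78 °C; ZnCl2, −78 °C → rt; then 4, Pd(PPh3)4 (5 mol %), THF, rt → 45 °C
Reagents that add atoms: none
Why: Bromine–lithium exchange, transmetalation to zinc and Negishi sp2–sp3 coupling with the benzylic bromide give the CH2 link directly, the arylzinc tolerates the ester, and no diarylcarbinol has to be deoxygenated next to a masked aldehyde.

Step 4
Reactants: 7 methyl 3-methoxy-2-{[4-(tert-butyldimethylsilyloxy)-5-methoxynaphthalen-1-yl]methyl}benzoate
Product: 8 (3-methoxy-2-{[4-(tert-butyldimethylsilyloxy)-5-methoxynaphthalen-1-yl]methyl}phenyl)methanol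
Conditions: DIBAL-H (2.5 equiv), CH2Cl2, −78 → 0 °C; Rochelle salt work-up
Reagents that add atoms: none
Why: Hydride reduction of the benzoate to the benzylic alcohol with DIBAL-H is routine and leaves the aryl silyl ether and the diarylmethane untouched.

Step 5
Reactants: 8 (3-methoxy-2-{[4-(tert-butyldimethylsilyloxy)-5-methoxynaphthalen-1-yl]methyl}phenyl)methanol
Product: 9 3-methoxy-2-{[4-(tert-butyldimethylsilyloxy)-5-methoxynaphthalen-1-yl]methyl}benzaldehyde
Conditions: Dess–Martin periodinane, CH2Cl2, 0 °C → rt
Reagents that add atoms: none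
Why: Dess–Martin oxidation stops at the aldehyde and is mild enough to spare the doubly benzylic CH2 and the electron-rich naphthalene.

Step 6
Reactants: 9 3-methoxy-2-{[4-(tert-butyldimethylsilyloxy)-5-methoxynaphthalen-1-yl]methyl}benzaldehyde, 10 methyl acrylate
Product: 12 methyl (1S,2S,4S)-4-[4-(tert-butyldimethylsilyloxy)-5-methoxynaphthalen-1-yl]-1-hydroxy-5-methoxy-1,2,3,4-tetrahydronaphthalene-2-carboxylate (all-cis), via photoenol 11 (not isolated)
Conditions: chiral TADDOL (2.2 equiv) of the sense that gives 12, Ti(Oi-Pr)4 (2.0 equiv), PhMe, rt, i-PrOH removed in vacuo; then 9, methyl acrylate (5 equiv), PhMe, degassed, hν (365 nm LED), 0 °C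
Reagents that add atoms: none
Why: Photoenolisation/Diels–Alder reaction: 365 nm light excites only the aldehyde n→π* band, the excited carbonyl takes a hydrogen from the doubly benzylic CH2 through a six-membered transition state, the (Z)-enol falls back to 9 by 1,5-H shift, and the (E)-enol 11 with the naphthyl group turned outward is held as a titanium dienolate and adds to acrylate 10 bound to the same metal. The closest known reaction type is the Ti(Oi-Pr)4-mediated photoenolisation/Diels–Alder reaction of 2-alkylbenzaldehydes with enones and its TADDOL-controlled enantioselective version, and acrylates are established dienophiles for free photoenols. The one new ring, the six-membered carbocycle C1–C2–C3–C4–C4a–C8a, is closed by an intermolecular suprafacial [4+2] cycloaddition that forms C1–C2 and C3–C4 in one event. C1 and C4 come out cis because OH and naphthyl both sit outward on the diene and the alkene adds to one face, C2 is set by endo approach of the ester under the Ti–O tether, and the absolute sense at all three centres comes from the TADDOLate shielding one face of the bound dienolate. The step needs only the out,out diene geometry and diene-face selectivity, since regio- and endo/exo selectivity affect C2 alone and that centre later becomes CH2; the substrate helps through its weak diarylmethane C–H bond, through the clash an inward naphthyl would suffer against the enol C–H, and through the enol oxygen as the covalent anchor for titanium.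

Step 7
Reactants: 12 methyl (1S,2S,4S)-4-[4-(tert-butyldimethylsilyloxy)-5-methoxynaphthalen-1-yl]-1-hydroxy-5-methoxy-1,2,3,4-tetrahydronaphthalene-2-carboxylate
Product: 13 (1S,2S,4S)-4-[4-(tert-butyldimethylsilyloxy)-5-methoxynaphthalen-1-yl]-1-hydroxy-5-methoxy-1,2,3,4-tetrahydronaphthalene-2-carboxylic acid
Conditions: Me3SnOH (6 equiv), 1,2-dichloroethane, 70 °C; cold dilute HCl wash
Reagents that add atoms: trimethyltin hydroxide, C[Sn](C)(C)O
Why: Trimethyltin hydroxide cleaves methyl esters by near-neutral acyl substitution, which should avoid the retro-aldol opening, β-elimination of the C1 hydroxyl and aryl silyl ether loss that aqueous hydroxide could cause.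

Step 8
Reactants: 13 (1S,2S,4S)-4-[4-(tert-butyldimethylsilyloxy)-5-methoxynaphthalen-1-yl]-1-hydroxy-5-methoxy-1,2,3,4-tetrahydronaphthalene-2-carboxylic acid
Product: 15 (1S,4S)-4-[4-(tert-butyldimethylsilyloxy)-5-methoxynaphthalen-1-yl]-5-methoxy-1,2,3,4-tetrahydronaphthalen-1-ol, via Barton ester 14 (not isolated)
Conditions: 1-hydroxypyridine-2(1H)-thione, DCC, CH2Cl2, 0 °C → rt, dark; then t-BuSH (excess), hν (visible, W lamp), rt
Reagents that add atoms: none
Why: Barton reductive decarboxylation: the thiohydroxamate ester fragments in a radical chain to the secondary C2 radical, which takes hydrogen from the thiol to give CH2 without touching C1 or C4, and the reductive, non-oxidising conditions suit the easily oxidised silyloxy-methoxynaphthalene better than an oxidative photoredox decarboxylation would.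

Step 9
Reactants: 15 (1S,4S)-4-[4-(tert-butyldimethylsilyloxy)-5-methoxynaphthalen-1-yl]-5-methoxy-1,2,3,4-tetrahydronaphthalen-1-ol
Product: 16 (1S,4S)-4-(4-hydroxy-5-methoxynaphthalen-1-yl)-5-methoxy-1,2,3,4-tetrahydronaphthalen-1-ol
Conditions: TBAF, AcOH, THF, 0 °C, degassed
Reagents that add atoms: none
Why: Fluoride cleavage of the aryl silyl ether, buffered with acetic acid and run without air, should free the naphthol without ionising the benzylic alcohol or oxidising the electron-rich naphthol.

**Compound list**

1 | 8-methoxynaphthalen-1-ol | COc1cccc2cccc(O)c12 | starting material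
2 | 4-bromo-8-methoxynaphthalen-1-ol | COc1cccc2c(Br)ccc(O)c12 | intermediate
3 | (4-bromo-8-methoxynaphthalen-1-yl)oxy(tert-butyl)dimethylsilane | COc1cccc2c(Br)ccc(O[Si](C)(C)C(C)(C)C)c12 | intermediate
4 | methyl 2-(bromomethyl)-3-methoxybenzoate | COC(=O)c1cccc(OC)c1CBr | starting material
5 | [4-(tert-butyldimethylsilyloxy)-5-methoxynaphthalen-1-yl]lithium (not isolated) | [Li]c1ccc(O[Si](C)(C)C(C)(C)C)c2c(OC)cccc12 | intermediate
6 | [4-(tert-butyldimethylsilyloxy)-5-methoxynaphthalen-1-yl]zinc chloride (not isolated) | Cl[Zn]c1ccc(O[Si](C)(C)C(C)(C)C)c2c(OC)cccc12 | intermediate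
7 | methyl 3-methoxy-2-{[4-(tert-butyldimethylsilyloxy)-5-methoxynaphthalen-1-yl]methyl}benzoate | COC(=O)c1cccc(OC)c1Cc1ccc(O[Si](C)(C)C(C)(C)C)c2c(OC)cccc12 | intermediate
8 | (3-methoxy-2-{[4-(tert-butyldimethylsilyloxy)-5-methoxynaphthalen-1-yl]methyl}phenyl)methanol | COc1cccc(CO)c1Cc1ccc(O[Si](C)(C)C(C)(C)C)c2c(OC)cccc12 | intermediate
9 | 3-methoxy-2-{[4-(tert-butyldimethylsilyloxy)-5-methoxynaphthalen-1-yl]methyl}benzaldehyde | COc1cccc(C=O)c1Cc1ccc(O[Si](C)(C)C(C)(C)C)c2c(OC)cccc12 | intermediate
10 | methyl acrylate | C=CC(=O)OC | starting material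
11 | (E)-photoenol of 9, a hydroxy-ortho-quinodimethane with OH and naphthyl both outward (the arylmethylene bond is formally Z because C3 carries OMe); bound to titanium in the flask, not isolated | O/C=C1/C(=C/c2ccc(O[Si](C)(C)C(C)(C)C)c3c(OC)cccc23)C(OC)=CC=C1 | intermediate
12 | methyl (1S,2S,4S)-4-[4-(tert-butyldimethylsilyloxy)-5-methoxynaphthalen-1-yl]-1-hydroxy-5-methoxy-1,2,3,4-tetrahydronaphthalene-2-carboxylate (OH, CO2Me and naphthyl all cis) | COc1cccc2c1[C@H](c1ccc(O[Si](C)(C)C(C)(C)C)c3c(OC)cccc13)C[C@H](C(=O)OC)[C@@H]2O | intermediate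
13 | (1S,2S,4S)-4-[4-(tert-butyldimethylsilyloxy)-5-methoxynaphthalen-1-yl]-1-hydroxy-5-methoxy-1,2,3,4-tetrahydronaphthalene-2-carboxylic acid | COc1cccc2c1[C@H](c1ccc(O[Si](C)(C)C(C)(C)C)c3c(OC)cccc13)C[C@H](C(=O)O)[C@@H]2O | intermediate
14 | 2-thioxopyridin-1(2H)-yl ester of acid 13 (Barton ester, not isolated) | COc1cccc2c1[C@H](c1ccc(O[Si](C)(C)C(C)(C)C)c3c(OC)cccc13)C[C@H](C(=O)On1ccccc1=S)[C@@H]2O | intermediate
15 | (1S,4S)-4-[4-(tert-butyldimethylsilyloxy)-5-methoxynaphthalen-1-yl]-5-methoxy-1,2,3,4-tetrahydronaphthalen-1-ol (cis) | COc1cccc2c1[C@H](c1ccc(O[Si](C)(C)C(C)(C)C)c3c(OC)cccc13)CC[C@@H]2O | intermediate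
16 | (1S,4S)-4-(4-hydroxy-5-methoxynaphthalen-1-yl)-5-methoxy-1,2,3,4-tetrahydronaphthalen-1-ol (cis) | COc1cccc2c1[C@H](c1ccc(O)c3c(OC)cccc13)CC[C@@H]2O | target

**Step count and risks**

Total steps: 9. Longest linear sequence: 9 steps (from 1; partner 4 and acrylate 10 are bought).

Steps most likely to fail:

Step 6. After excitation, triplet energy may pass from the aldehyde to the neighbouring alkoxynaphthalene (the lower triplet) faster than the hydrogen transfer, so that no dienol forms. Alternatively, the dienolate may add to the monodentate acrylate with poor face selectivity, or partly off the metal. The fallback uses no light. It sets out from ester 7 and comes back at 15. LDA (THF, −78 °C) removes a diarylmethane proton ortho to the ester, the anion adds to allyl acrylate, and the ester enolate closes onto the benzoate (Michael–Dieckmann annulation). This gives racemic allyl 4-[4-(tert-butyldimethylsilyloxy)-5-methoxynaphthalen-1-yl]-5-methoxy-1-oxo-1,2,3,4-tetrahydronaphthalene-2-carboxylate F1. Pd(PPh3)4 with HCO2H/Et3N (Tsuji deallylation–decarboxylation) then gives racemic 4-[4-(tert-butyldimethylsilyloxy)-5-methoxynaphthalen-1-yl]-5-methoxy-3,4-dihydronaphthalen-1(2H)-one F2. Corey–Bakshi–Shibata reduction with (R)-Me-CBS and BH3·SMe2 sets C1 as S under reagent control, so the (4S) half of the ketone becomes 15 and the (4R) half becomes the trans alcohol (1S,4R)-4-[4-(tert-butyldimethylsilyloxy)-5-methoxynaphthalen-1-yl]-5-methoxy-1,2,3,4-tetrahydronaphthalen-1-ol F3, which is removed by chromatography. This can deliver at most half of the material as 15.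

Step 8. The free cis-β-hydroxyl may intercept the activated acid (β-lactone or oligoester formation) before the thiohydroxamate ester forms, or thiyl radicals may reversibly abstract the doubly benzylic C4–H and erode the cis relationship. The fallback sets out from acid 13 and comes back at 15. Dess–Martin oxidation of the C1 hydroxyl gives the β-keto acid (4S)-4-[4-(tert-butyldimethylsilyloxy)-5-methoxynaphthalen-1-yl]-5-methoxy-1-oxo-1,2,3,4-tetrahydronaphthalene-2-carboxylic acid F4. On gentle warming it loses CO2 to give (4S)-4-[4-(tert-butyldimethylsilyloxy)-5-methoxynaphthalen-1-yl]-5-methoxy-3,4-dihydronaphthalen-1(2H)-one F5. Reduction with (R)-Me-CBS and BH3·SMe2 then re-installs the (1S) carbinol under reagent control to give 15.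

Step 1. Bromination may also take place ortho to the hydroxyl (C2) or twice, giving a mixture that is hard to separate. The fallback fixes the para position through oxygen instead of halogen; it sets out from 1 and comes back at 7. Teuber oxidation with Fremy's salt (aqueous KH2PO4/acetone) gives 5-methoxy-1,4-naphthoquinone F6, and Na2S2O4 reduces it to 5-methoxynaphthalene-1,4-diol F7. PhNTf2/Et3N triflates the unhindered hydroxyl that is not hydrogen-bonded to the methoxy group, giving 4-hydroxy-5-methoxynaphthalen-1-yl trifluoromethanesulfonate F8. TBSCl/imidazole then gives 4-(tert-butyldimethylsilyloxy)-5-methoxynaphthalen-1-yl trifluoromethanesulfonate F9. Negishi coupling of F9 (Pd(OAc)2/SPhos, THF) with [2-methoxy-6-(methoxycarbonyl)benzyl]zinc bromide F10, made from 4 with zinc dust and LiCl, gives 7.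

**Further compounds**

F1 | step 6 | allyl 4-[4-(tert-butyldimethylsilyloxy)-5-methoxynaphthalen-1-yl]-5-methoxy-1-oxo-1,2,3,4-tetrahydronaphthalene-2-carboxylate (racemic) | COc1cccc2c1C(c1ccc(O[Si](C)(C)C(C)(C)C)c3c(OC)cccc13)CC(C(=O)OCC=C)C2=O
F2 | step 6 | 4-[4-(tert-butyldimethylsilyloxy)-5-methoxynaphthalen-1-yl]-5-methoxy-3,4-dihydronaphthalen-1(2H)-one (racemic) | COc1cccc2c1C(c1ccc(O[Si](C)(C)C(C)(C)C)c3c(OC)cccc13)CCC2=O
F3 | step 6 | (1S,4R)-4-[4-(tert-butyldimethylsilyloxy)-5-methoxynaphthalen-1-yl]-5-methoxy-1,2,3,4-tetrahydronaphthalen-1-ol (trans) | COc1cccc2c1[C@@H](c1ccc(O[Si](C)(C)C(C)(C)C)c3c(OC)cccc13)CC[C@@H]2O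
F4 | step 8 | (4S)-4-[4-(tert-butyldimethylsilyloxy)-5-methoxynaphthalen-1-yl]-5-methoxy-1-oxo-1,2,3,4-tetrahydronaphthalene-2-carboxylic acid | COc1cccc2c1[C@H](c1ccc(O[Si](C)(C)C(C)(C)C)c3c(OC)cccc13)CC(C(=O)O)C2=O
F5 | step 8 | (4S)-4-[4-(tert-butyldimethylsilyloxy)-5-methoxynaphthalen-1-yl]-5-methoxy-3,4-dihydronaphthalen-1(2H)-one | COc1cccc2c1[C@H](c1ccc(O[Si](C)(C)C(C)(C)C)c3c(OC)cccc13)CCC2=O
F6 | step 1 | 5-methoxy-1,4-naphthoquinone | COc1cccc2C(=O)C=CC(=O)c12
F7 | step 1 | 5-methoxynaphthalene-1,4-diol | COc1cccc2c(O)ccc(O)c12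
F8 | step 1 | 4-hydroxy-5-methoxynaphthalen-1-yl trifluoromethanesulfonate | COc1cccc2c(OS(=O)(=O)C(F)(F)F)ccc(O)c12
F9 | step 1 | 4-(tert-butyldimethylsilyloxy)-5-methoxynaphthalen-1-yl trifluoromethanesulfonate | COc1cccc2c(OS(=O)(=O)C(F)(F)F)ccc(O[Si](C)(C)C(C)(C)C)c12
F10 | step 1 | [2-methoxy-6-(methoxycarbonyl)benzyl]zinc bromide | COC(=O)c1cccc(OC)c1C[Zn]Br
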